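**Plan**

- Retrosynthesis: the aryl–CH2 bond of the methylene bridge is cut last. This gives a pyranone that already carries the bridge carbon as CH2–NHMe2+ and a fully substituted acylphloroglucinol with one free ring carbon. The pyranone is then cut at C3–CH2 (Mannich), at the lactone O1–C2 bond and at one chain C–C bond (β-keto ester dianion + propanoyl amide). The arene is cut at O–Me, at the C-prenyl bond (Claisen–Cope from an O-prenyl ether), at the two MOM ethers and at the aryl–acyl bond, back to phloroglucinol.
- Forward: the pyranone ring is closed by lactonisation of an open-chain triketide and then aminomethylated. The benzene ring is bought and substituted in six steps. The two rings are joined in the last step with no protecting group left.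
- Enabling feature: C3 of the 4-hydroxy-2-pyranone ring lies between the lactone C2=O and the C4 enol, so a CH2–NR2 group on it is expelled to give the 3-methylidene-pyran-2,4-dione. This reverses the polarity of the nucleophilic C3 into an electrophilic exocyclic carbon. The phloroglucinol ring has exactly one unsubstituted carbon, ortho to an OH and the OMe and para to the chelated OH.
- Stereochemistry: none to set.

Key step: step 10

Remark: the target has no stereocentre, and its only non-ring C=C carries two identical methyl groups, so the achiral compound itself is the required single species.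

**Route**

Step 1
Reactants: 1 ethyl 3-oxopentanoate; 2 N-methoxy-N-methylpropanamide
Product: 3 ethyl 4-methyl-3,5-dioxoheptanoate
Conditions: LDA (2.2 equiv), THF, −78 → 0 °C; then 2, −78 → 0 °C; aq. HCl quench
Reagents that add atoms: none
Why: γ-Acylation of a β-keto ester dianion by a Weinreb-type amide: the more basic γ-carbanion should attack 2, and the chelated tetrahedral adduct should hold until the acidic quench, so that the more acidic product 3 cannot quench unreacted dianion; C4 of 3 is enolisable and becomes sp2 in step 2, so its configuration is of no consequence.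

Step 2
Reactants: 3 ethyl 4-methyl-3,5-dioxoheptanoate
Product: 4 6-ethyl-4-hydroxy-5-methyl-2H-pyran-2-one
Conditions: DBU (1.2 equiv), toluene, reflux; then 1 M HCl
Reagents that add atoms: none
Why: Base-mediated lactonisation of a 3,5-dioxo ester: the C5 enolate oxygen should close the six-membered ring on the ester carbonyl (6-exo-trig acyl substitution, loss of ethoxide), with the aromatic 4-hydroxy-2-pyranone as the thermodynamic sink.

Step 3
Reactants: 4 6-ethyl-4-hydroxy-5-methyl-2H-pyran-2-one
Product: 5 1-(6-ethyl-4-hydroxy-5-methyl-2-oxo-2H-pyran-3-yl)-N,N-dimethylmethanaminium iodide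
Conditions: Eschenmoser's salt (1.05 equiv), MeCN, 0 °C → rt; precipitation with Et2O, filtration
Reagents that add atoms: Eschenmoser's salt (N,N-dimethylmethyleneiminium iodide), C=[N+](C)C.[I-]
Why: Mannich reaction with a preformed iminium salt: C3 is the only nucleophilic carbon of the 4-hydroxy-2-pyranone, and without base the product stays N-protonated, which should block premature loss of the amine and the homodimerisation that would follow.

Step 4
Reactants: 6 phloroglucinol (benzene-1,3,5-triol); 7 2-methylpropanoyl chloride
Product: 8 2-methyl-1-(2,4,6-trihydroxyphenyl)propan-1-one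
Conditions: AlCl3 (3.5 equiv), PhNO2/CH2Cl2, rt → 45 °C; ice/HCl
Reagents that add atoms: none
Why: Friedel–Crafts C-acylation of a symmetrical, highly activated arene: the three ring positions of 6 are equivalent and the first acyl group deactivates the ring towards a second.

Step 5
Reactants: 8 2-methyl-1-(2,4,6-trihydroxyphenyl)propan-1-one
Product: 9 1-[2-hydroxy-4,6-bis(methoxymethoxy)phenyl]-2-methylpropan-1-one
Conditions: MOMCl (2.2 equiv), i-Pr2NEt (2.5 equiv), CH2Cl2, 0 °C → rt
Reagents that add atoms: chloromethyl methyl ether (MOMCl), COCCl
Why: Selective MOM etherification: the hydroxyl hydrogen-bonded to the ketone carbonyl is the least nucleophilic, so two equivalents of MOMCl should cap the 4-OH and one of the two equivalent ortho-OH groups and leave one chelated OH free.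

Step 6
Reactants: 9 1-[2-hydroxy-4,6-bis(methoxymethoxy)phenyl]-2-methylpropan-1-one; 10 3-methylbut-2-en-1-ol
Product: 11 1-{2,4-bis(methoxymethoxy)-6-[(3-methylbut-2-en-1-yl)oxy]phenyl}-2-methylpropan-1-one
Conditions: PPh3, DIAD, THF, 0 °C → rt
Reagents that add atoms: none
Why: Mitsunobu etherification: the chelated phenol is acidic enough to serve as pronucleophile, and the primary allylic oxyphosphonium should be displaced at carbon (SN2) to give the aryl prenyl ether without C-alkylation.

Step 7
Reactants: 11 1-{2,4-bis(methoxymethoxy)-6-[(3-methylbut-2-en-1-yl)oxy]phenyl}-2-methylpropan-1-one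
Product: 14 1-[6-hydroxy-2,4-bis(methoxymethoxy)-3-(3-methylbut-2-en-1-yl)phenyl]-2-methylpropan-1-one, via ortho-dienone 12 (not isolated), via para-dienone 13 (not isolated)
Conditions: PhNEt2, 200 °C, N2
Reagents that add atoms: none
Why: Aromatic Claisen rearrangement followed by Cope rearrangement (para-Claisen): a [3,3] shift to the free ortho carbon should give dienone 12 with a crowded 1,1-dimethylallyl group, a second [3,3] shift should relay it as a normal prenyl group to the para carbon between the two MOM ethers (13), and enolisation should restore the arene, which removes the transient sp3 centres.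

Step 8
Reactants: 14 1-[6-hydroxy-2,4-bis(methoxymethoxy)-3-(3-methylbut-2-en-1-yl)phenyl]-2-methylpropan-1-one
Product: 15 1-[6-methoxy-2,4-bis(methoxymethoxy)-3-(3-methylbut-2-en-1-yl)phenyl]-2-methylpropan-1-one
Conditions: MeI, K2CO3, DMF, rt → 40 °C
Reagents that add atoms: iodomethane, CI
Why: Williamson O-methylation of the one free (chelated) phenol; the other two oxygens are capped, so no other site competes.

Step 9
Reactants: 15 1-[6-methoxy-2,4-bis(methoxymethoxy)-3-(3-methylbut-2-en-1-yl)phenyl]-2-methylpropan-1-one
Product: 16 1-[2,4-dihydroxy-6-methoxy-3-(3-methylbut-2-en-1-yl)phenyl]-2-methylpropan-1-one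
Conditions: HCl (from conc. HCl, ca. 3 M), MeOH, rt
Reagents that add atoms: none
Why: Acid-catalysed acetal exchange with methanol (MOM cleavage) should free both phenols at room temperature, where the aryl methyl ether is stable and cyclisation of the prenyl group onto a neighbouring phenol should stay slow.

Step 10
Reactants: 5 1-(6-ethyl-4-hydroxy-5-methyl-2-oxo-2H-pyran-3-yl)-N,N-dimethylmethanaminium iodide; 16 1-[2,4-dihydroxy-6-methoxy-3-(3-methylbut-2-en-1-yl)phenyl]-2-methylpropan-1-one
Product: 18 3-{[2,4-dihydroxy-6-methoxy-3-(3-methylbut-2-en-1-yl)-5-(2-methylpropanoyl)phenyl]methyl}-6-ethyl-4-hydroxy-5-methyl-2H-pyran-2-one, via pyranone methide 17 (not isolated)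
Conditions: 5 (1.0 equiv), 16 (1.2 equiv), NaOAc (2 equiv), MeCN, 60 °C; 1 M HCl work-up
Reagents that add atoms: none
Why: Acetate frees the zwitterionic Mannich base, whose pyranone enolate expels dimethylamine (E1cB) to give 17, an exocyclic enone activated by both the C2 lactone and the C4 ketone carbonyl; the phenol(ate) of 16 then adds through its only unsubstituted ring carbon to the methylidene carbon (Friedel–Crafts-type conjugate addition), and proton shifts restore the benzene ring and the 4-hydroxy-2-pyranone. The closest known reaction type is the Mannich-base (elimination–Michael addition) alkylation of acylphloroglucinols and 4-hydroxy-2-pyranones used for methylene-bridged dimers. No ring is closed and no stereocentre is formed. The step needs C- over O-alkylation, attack at the free carbon and not at the prenylated one, and cross- over homo-coupling: O-adducts and adducts at the substituted carbon cannot rearomatise and should revert, each partner has a single reactive carbon, and the preformed, isolated Mannich salt (no free formaldehyde, no free 4 at the start) with a small excess of 16 should hold back the bis-pyranone.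

**Compound list**

1 | ethyl 3-oxopentanoate | CCC(=O)CC(=O)OCC | starting material
2 | N-methoxy-N-methylpropanamide | CCC(=O)N(C)OC | starting material
3 | ethyl 4-methyl-3,5-dioxoheptanoate (racemic, enolisable at C4) | CCC(=O)C(C)C(=O)CC(=O)OCC | intermediate
4 | 6-ethyl-4-hydroxy-5-methyl-2H-pyran-2-one | CCc1oc(=O)cc(O)c1C | intermediate
5 | 1-(6-ethyl-4-hydroxy-5-methyl-2-oxo-2H-pyran-3-yl)-N,N-dimethylmethanaminium iodide | CCc1oc(=O)c(C[NH+](C)C)c(O)c1C.[I-] | intermediate
6 | phloroglucinol (benzene-1,3,5-triol) | Oc1cc(O)cc(O)c1 | starting material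
7 | 2-methylpropanoyl chloride | CC(C)C(=O)Cl | starting material
8 | 2-methyl-1-(2,4,6-trihydroxyphenyl)propan-1-one | CC(C)C(=O)c1c(O)cc(O)cc1O | intermediate
9 | 1-[2-hydroxy-4,6-bis(methoxymethoxy)phenyl]-2-methylpropan-1-one | CC(C)C(=O)c1c(O)cc(OCOC)cc1OCOC | intermediate
10 | 3-methylbut-2-en-1-ol | CC(C)=CCO | starting material
11 | 1-{2,4-bis(methoxymethoxy)-6-[(3-methylbut-2-en-1-yl)oxy]phenyl}-2-methylpropan-1-one | CC(C)C(=O)c1c(OCC=C(C)C)cc(OCOC)cc1OCOC | intermediate
12 | 3,5-bis(methoxymethoxy)-6-(2-methylbut-3-en-2-yl)-2-(2-methylpropanoyl)cyclohexa-2,4-dien-1-one (racemic, transient) | CC(C)C(=O)C1=C(OCOC)C=C(OCOC)C(C(C)(C)C=C)C1=O | intermediate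
13 | 3,5-bis(methoxymethoxy)-4-(3-methylbut-2-en-1-yl)-2-(2-methylpropanoyl)cyclohexa-2,5-dien-1-one (racemic, transient) | CC(C)C(=O)C1=C(OCOC)C(CC=C(C)C)C(OCOC)=CC1=O | intermediate
14 | 1-[6-hydroxy-2,4-bis(methoxymethoxy)-3-(3-methylbut-2-en-1-yl)phenyl]-2-methylpropan-1-one | CC(C)C(=O)c1c(O)cc(OCOC)c(CC=C(C)C)c1OCOC | intermediate
15 | 1-[6-methoxy-2,4-bis(methoxymethoxy)-3-(3-methylbut-2-en-1-yl)phenyl]-2-methylpropan-1-one | CC(C)C(=O)c1c(OC)cc(OCOC)c(CC=C(C)C)c1OCOC | intermediate
16 | 1-[2,4-dihydroxy-6-methoxy-3-(3-methylbut-2-en-1-yl)phenyl]-2-methylpropan-1-one | CC(C)C(=O)c1c(OC)cc(O)c(CC=C(C)C)c1O | intermediate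
17 | 6-ethyl-5-methyl-3-methylidene-2H-pyran-2,4(3H)-dione (transient) | CCC1=C(C)C(=O)C(=C)C(=O)O1 | intermediate
18 | 3-{[2,4-dihydroxy-6-methoxy-3-(3-methylbut-2-en-1-yl)-5-(2-methylpropanoyl)phenyl]methyl}-6-ethyl-4-hydroxy-5-methyl-2H-pyran-2-one | CCc1oc(=O)c(Cc2c(O)c(CC=C(C)C)c(O)c(C(=O)C(C)C)c2OC)c(O)c1C | target

**Count and risks**

Total steps: 10. Longest linear sequence: 7 steps (steps 4–9, then step 10); the pyranone branch has 3 steps before the union.

Steps most likely to fail:

1. Step 10. The methide may be consumed by homodimerisation with pyranone set free by retro-Mannich reaction, or by O-alkylation of the phenol. Fallback: the roles of the partners would be exchanged. Arene 16 would be aminomethylated at its one free ring carbon with Eschenmoser's salt (CH2Cl2, rt; NaHCO3 wash) to give 1-{3-[(dimethylamino)methyl]-4,6-dihydroxy-2-methoxy-5-(3-methylbut-2-en-1-yl)phenyl}-2-methylpropan-1-one F1. F1 would then be heated with pyranone 4 (dioxane, 100 °C), so that the ortho-quinone methide of the phloroglucinol is trapped by C3 of 4. This sets out from 16 (with 4) and comes back to the route at 18.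

2. Step 7. Tautomerisation of the ortho-dienone to the reverse-prenylated phenol may outrun the Cope shift, and MOM groups may be lost or the product may cyclise at 200 °C. Fallback: the sigmatropic transfer would be replaced by direct C-prenylation of a phenolate. Compound 9 would be O-methylated (MeI, K2CO3, DMF) to 1-[2-methoxy-4,6-bis(methoxymethoxy)phenyl]-2-methylpropan-1-one F2. The MOM groups would be removed (HCl, MeOH, rt) to give 1-(2,4-dihydroxy-6-methoxyphenyl)-2-methylpropan-1-one F3. F3 would be alkylated with prenyl bromide (DBU, THF, 0 °C → rt) at the carbon between the two hydroxyls, with the regioisomer prenylated next to the methoxy group removed by chromatography. This sets out from 9 and comes back to the route at 16.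

3. Step 1. The γ-branched dianion may react sluggishly or at oxygen, and the triketide may suffer retro-Claisen cleavage on work-up. Fallback: the anionic acylation would be replaced by a neutral Mukaiyama-type γ-acylation. Compound 1 would be converted (TMSCl, Et3N; then LDA, TMSCl, THF, −78 °C) into 1-ethoxy-1,3-bis(trimethylsilyloxy)penta-1,3-diene F4 (mixture of geometric isomers). F4 would be treated with propanoyl chloride (CH2Cl2, −78 °C → rt) and worked up with aqueous acid. This sets out from 1 and comes back to the route at 3.

**Further compounds**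

F1 | step 10 | 1-{3-[(dimethylamino)methyl]-4,6-dihydroxy-2-methoxy-5-(3-methylbut-2-en-1-yl)phenyl}-2-methylpropan-1-one | CC(C)C(=O)c1c(OC)c(CN(C)C)c(O)c(CC=C(C)C)c1O
F2 | step 7 | 1-[2-methoxy-4,6-bis(methoxymethoxy)phenyl]-2-methylpropan-1-one | CC(C)C(=O)c1c(OC)cc(OCOC)cc1OCOC
F3 | step 7 | 1-(2,4-dihydroxy-6-methoxyphenyl)-2-methylpropan-1-one | CC(C)C(=O)c1c(OC)cc(O)cc1O
F4 | step 1 | 1-ethoxy-1,3-bis(trimethylsilyloxy)penta-1,3-diene (mixture of geometric isomers) | CC=C(O[Si](C)(C)C)C=C(OCC)O[Si](C)(C)C
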